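The leftover starting material in the green run was what I looked at first; before charging the next flask I had to decide whether to leave the gas alone or speed it up.

| flask | starting material | gas phase | remark | time |
|---|---|---|---|---|
| green | 2.1 M | 200 mM (held) | run made earlier |  |
| flask | 1.5 M | 200 mM (held) |  | 8.0 min |

- green (time / min: target / %, starting material / %): 0.667: 5.3, 93.2; 1.33: 10.4, 86.6; 3.00: 16.8, 69.8; 8.00: 19.7, 26.1

(each reading ± 0.3 percentage points)

- at the start none of the gas phase is in solution

1. amount of target at 8.0 min, in percent of the starting material charged
2. the change that raises the amount of target at 8.0 min, in percent of the starting material charged most ("none" if none brings more than 2 percentage points) (epsilon / alpha / none)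
3. amount of target at 8.0 min, in percent of the starting material charged, after alpha

- epsilon: doubling the saturation concentration of gas phase, all else as stated
- alpha: doubling the transfer coefficient of the gas phase, all else as stated

Between 0.667 min and 3.00 min that leftover fell in a nearly straight line, and at the green charge this meant a feed of 0.211 M min⁻¹, as if a steady supply of dissolving gas were being consumed. So I carried one quantity to the new flask: the run-out time, the charge of starting material divided by that feed 7.12 min. Up to that time I expected target to be made, and after it I expected target to be lost.

In the green run target first rose by 0.164 M min⁻¹ and levelled near 0.414 M. I took loss to balance making at that level, which gave a loss of 0.397 min⁻¹ on the target standing. I reckoned on 0.879 min of pure loss in the flask before its reading, so my figure was 19.5 % of the charge.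

Doubling either gas setting should double the feed and bring the run-out time down to 3.56 min. I reckoned that even a level of 0.828 M then decays to 9.47 % of the charge, so I chose to leave the gas as it was.

The forecast gave 23 %, above my figure, with 10 % after alpha and none as the best change, saying “Neither change helps at 8 min”.

The flask gave 18.6 %. The best change was none, since epsilon moved target by −14 percentage points and alpha by −9.1 points, leaving 9.44 % after alpha.

    gas phase ⇌ dissolved gas, rate k1*(csat - [dissolved gas]) (kL = 0.0216 s⁻¹)
    dissolved gas + target → over-reacted product (k = 0.0326 M⁻¹ s⁻¹)
    target → over-reaction product (k = 0.00382 s⁻¹)
    target ⇌ isomer of the product (K = 1.63, k = 0.00371 s⁻¹)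
    starting material + dissolved gas → target (k = 0.0953 M⁻¹ s⁻¹)

This flask still held 13 % of its starting material at 8.00 min, a little past the run-out time of 7.12 min, so the feed had slackened towards the end. Target in this flask stood at 18.6 % partly through the bottleneck of the uptake of gas phase as dissolved gas and partly through the reading at that time and not ten times later: with that bottleneck taken away the flask held 2.95 % of target, and at 80.0 min it held 0.00612 %. The neighbour flask left until 15 min, twice the run-out time, held 3.68 % of target.

All runs are calculated with made-up constants; noise was put on by code.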